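**Plan**
1. The target is the hydrogen malonate of ent-copalol (5R,9R,10R; labdane numbering is used throughout). The ester C15–O bond is cut last.
2. Enabling feature: in ring A the bonds C3–C4 and C5–C10 flank C4–C5 and lie opposite C1–C2, so ring A is a retro-[4+2] ring. Cutting both bonds gives a diene C10=C1–C2=C3 and a dienophile C4=C5 that are already joined through C6–C9, so one intramolecular Diels–Alder reaction closes rings A and B together.
3. Helpers: C18 is carried as CHO (activates C4=C5) and C2 carries OEt (activates the diene and leaves a C2 ketone instead of a ring-A alkene next to C8=C17). One Wolff–Kishner step removes both and frees O15.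
4. Forward: geranyl acetate gives C1, C9–C16 and C20; 6-methylhept-5-en-2-one gives C4–C8 and C17–C19 (C8–C9 by conjugate addition); a Stille coupling adds C2–C3. Then cycloaddition, reduction, malonylation.
5. Stereochemistry: C9 comes from a Cu/Tol-BINAP conjugate addition; C10 and C5 follow from C9 in the endo, chair-tether transition state; 13E comes from geranyl acetate; the diene and dienophile geometries come from s-trans enolate trapping and SeO2 oxidation.

Key step: step 9

Assumption: the Tol-BINAP antipode that delivers the alkenyl group to give the (6R) centre of 10 is fixed in a first screen, and the route is written for it.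

**Step 1**
Reactants: 1 geranyl acetate
Product: 2 (2E,6E)-8-hydroxy-3,7-dimethylocta-2,6-dien-1-yl acetate
Conditions: SeO2 (cat.), t-BuOOH, salicylic acid (cat.), CH2Cl2, 0 °C → rt
Reagents that add atoms: selenium dioxide O=[Se]=O (catalytic oxygen carrier); tert-butyl hydroperoxide CC(C)(C)OO (terminal oxidant)
Why: SeO2-catalysed allylic oxidation (ene reaction then [2,3]-sigmatropic shift) should attack only the electron-rich terminal alkene at its (E)-methyl group, as is usual for geranyl esters, so the (6E) allylic alcohol is expected.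

**Step 2**
Reactants: 2 (2E,6E)-8-hydroxy-3,7-dimethylocta-2,6-dien-1-yl acetate
Product: 3 (2E,6E)-3,7-dimethyl-8-oxoocta-2,6-dien-1-yl acetate
Conditions: MnO2, CH2Cl2, rt
Reagents that add atoms: none
Why: MnO2 oxidation of a primary allylic alcohol should stop at the enal without E/Z isomerisation.

**Step 3**
Reactants: 4 6-methylhept-5-en-2-one
Product: 5 N'-(6-methylhept-5-en-2-ylidene)-2,4,6-triisopropylbenzenesulfonohydrazide
Conditions: 2,4,6-triisopropylbenzenesulfonohydrazide, HCl (cat.), MeOH, rt
Reagents that add atoms: 2,4,6-triisopropylbenzenesulfonohydrazide CC(C)c1cc(C(C)C)c(S(=O)(=O)NN)c(C(C)C)c1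
Why: Acid-catalysed condensation of the methyl ketone with the arenesulfonyl hydrazide gives the hydrazone needed for a Shapiro reaction.

**Step 4**
Reactants: 5 N'-(6-methylhept-5-en-2-ylidene)-2,4,6-triisopropylbenzenesulfonohydrazide
Product: 7 2-bromo-6-methylhepta-1,5-diene, via vinyllithium 6 (not isolated)
Conditions: n-BuLi (2.2 equiv), TMEDA, hexane/THF, −78 → 0 °C; then BrCH2CH2Br, −78 °C
Reagents that add atoms: 1,2-dibromoethane BrCCBr
Why: In the Shapiro reaction the hydrazone dianion forms at the less hindered methyl group and loses sulfinate and N2 to give the 2-lithio-1-alkene, which takes bromine from 1,2-dibromoethane.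

**Step 5**
Reactants: 3 (2E,6E)-3,7-dimethyl-8-oxoocta-2,6-dien-1-yl acetate; 7 2-bromo-6-methylhepta-1,5-diene
Product: 10 (2E,6R,7E)-3,7-dimethyl-6-(6-methylhepta-1,5-dien-2-yl)-8-(trifluoromethylsulfonyloxy)octa-2,7-dien-1-yl acetate, via Grignard reagent 8 (not isolated), via TMS enol ether 9 (not isolated)
Conditions: 7, Mg, THF; then 3, CuTC (5 mol %), Tol-BINAP (6 mol %, whichever enantiomer delivers the 6R centre), TMSCl, Et2O, −78 °C, slow addition; then CsF, PhNTf2, DME, rt
Reagents that add atoms: N-phenylbis(trifluoromethanesulfonimide) O=S(=O)(N(c1ccccc1)S(=O)(=O)C(F)(F)F)C(F)(F)F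
Why: The Cu(I)/Tol-BINAP-catalysed, TMSCl-accelerated enantioselective conjugate addition of the alkenyl Grignard reagent to the β-carbon (C9) of the s-trans enal should set C9 under ligand control and give the silyl enol ether with oxygen cis to the C10 methyl group, which fluoride-mediated O-triflation converts with retention into the (E)-enol triflate, while the allylic acetate is expected to survive at −78 °C.

**Step 6**
Reactants: 10 (2E,6R,7E)-3,7-dimethyl-6-(6-methylhepta-1,5-dien-2-yl)-8-(trifluoromethylsulfonyloxy)octa-2,7-dien-1-yl acetate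
Product: 11 (2E,6R,7E)-6-[(5E)-7-hydroxy-6-methylhepta-1,5-dien-2-yl]-3,7-dimethyl-8-(trifluoromethylsulfonyloxy)octa-2,7-dien-1-yl acetate
Conditions: SeO2 (cat.), t-BuOOH, CH2Cl2, 0 °C
Reagents that add atoms: selenium dioxide O=[Se]=O (catalytic oxygen carrier); tert-butyl hydroperoxide CC(C)(C)OO (terminal oxidant)
Why: SeO2 allylic oxidation should again select the terminal isopropylidene group and its (E)-methyl, because the enol triflate, the acetate-bearing alkene and the 1,1-disubstituted alkene are all poorer partners in the ene step.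

**Step 7**
Reactants: 11 (2E,6R,7E)-6-[(5E)-7-hydroxy-6-methylhepta-1,5-dien-2-yl]-3,7-dimethyl-8-(trifluoromethylsulfonyloxy)octa-2,7-dien-1-yl acetate
Product: 12 (2E,6R,7E)-3,7-dimethyl-6-[(5E)-6-methyl-7-oxohepta-1,5-dien-2-yl]-8-(trifluoromethylsulfonyloxy)octa-2,7-dien-1-yl acetate
Conditions: MnO2, CH2Cl2, rt
Reagents that add atoms: none
Why: MnO2 oxidation of the primary allylic alcohol should give the (E)-2-methylenal that serves as the dienophile, with all other groups untouched.

**Step 8**
Reactants: 12 (2E,6R,7E)-3,7-dimethyl-6-[(5E)-6-methyl-7-oxohepta-1,5-dien-2-yl]-8-(trifluoromethylsulfonyloxy)octa-2,7-dien-1-yl acetate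
Product: 13 (2E,6R,7E)-9-ethoxy-3,7-dimethyl-6-[(5E)-6-methyl-7-oxohepta-1,5-dien-2-yl]deca-2,7,9-trien-1-yl acetate
Conditions: CH2=C(OEt)SnBu3, Pd2(dba)3 (cat.), AsPh3, LiCl, NMP, rt, BHT
Reagents that add atoms: tributyl(1-ethoxyvinyl)stannane CCCC[Sn](CCCC)(CCCC)C(=C)OCC
Why: Stille coupling of the enol triflate with the α-ethoxyvinylstannane should build the 2-ethoxy diene with retention of the C1=C10 geometry under neutral conditions that tolerate the enal, do not touch the bis-allylic C9 centre, and at room temperature with an arsine ligand should not ionise the allylic acetate.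

**Step 9**
Reactants: 13 (2E,6R,7E)-9-ethoxy-3,7-dimethyl-6-[(5E)-6-methyl-7-oxohepta-1,5-dien-2-yl]deca-2,7,9-trien-1-yl acetate
Product: 15 (13E)-15-acetoxy-2-oxo-ent-labda-8(17),13-dien-18-al, via cycloadduct enol ether 14 (not isolated)
Conditions: Me2AlCl (2.2 equiv), CH2Cl2, −78 → −20 °C; then 1 M HCl, THF, 0 °C
Reagents that add atoms: water O
Why: Me2AlCl binds the aldehyde of 13 and lowers the LUMO of the (E)-2-methylenal, which then adds to the 2-ethoxy diene in a concerted, asynchronous intramolecular [4+2] cycloaddition that forms C5–C10 and C3–C4 together. The closest known reaction type is the Lewis-acid-promoted type 1 intramolecular Diels–Alder reaction of (E,E,E)-1,3,9-decatrienals to trans-fused octalins. Ring A (C1–C5, C10) closes as the six-membered cycloadduct ring, and ring B (C5–C10) closes at the same time as a six-membered ring through the four-atom C6–C9 tether, which also fixes the regiochemistry. C5 and C10 are set relative to each other by the (E)-diene and (E)-dienophile in the endo transition state (aluminium-bound CHO under the diene, tether exo), which should give the trans ring fusion with H-5 anti to C-20 and the formyl group equatorial on C4; C10 is set relative to C9 by a chair-like tether with the C11 chain pseudo-equatorial, so that the dienophile adds to the diene face opposite that chain; C4 stays a stereocentre only until step 10. The step needs endo over exo selectivity and one diene face, which the aluminium-bound formyl group and the equatorial preference of the C9 substituent are expected to secure, while the unactivated C8=C17 and C13=C14 alkenes should not react. Aqueous HCl then hydrolyses the enol ether of 14 to the C2 ketone.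

**Step 10**
Reactants: 15 (13E)-15-acetoxy-2-oxo-ent-labda-8(17),13-dien-18-al
Product: 17 ent-copalol [(13E)-ent-labda-8(17),13-dien-15-ol], via bis-hydrazone 16 (not isolated)
Conditions: N2H4·H2O, KOH, diethylene glycol, 130 °C then 200 °C, degassed
Reagents that add atoms: none
Why: Wolff–Kishner reduction (Huang–Minlon procedure) should turn the C2 ketone into CH2 and the non-enolisable C18 aldehyde into the second C4 methyl group through their hydrazones (the equatorial formyl group is anti to C2, so no cyclic azine can form), while KOH saponifies the acetate and the isolated alkenes and the three stereocentres are left alone.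

**Step 11**
Reactants: 17 ent-copalol [(13E)-ent-labda-8(17),13-dien-15-ol]
Product: 18 ent-copalyl hydrogen malonate (target)
Conditions: Meldrum's acid, toluene, 100 °C
Reagents that add atoms: Meldrum's acid (2,2-dimethyl-1,3-dioxane-4,6-dione) CC1(C)OC(=O)CC(=O)O1
Why: Alcoholysis of Meldrum's acid by the primary allylic alcohol opens the dioxanedione and releases acetone, which should give the malonic acid half ester directly without a protecting group.

**Compound list**
1 | geranyl acetate | CC(C)=CCC/C(C)=C/COC(C)=O | starting material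
2 | (2E,6E)-8-hydroxy-3,7-dimethylocta-2,6-dien-1-yl acetate | OC/C(C)=C/CC/C(C)=C/COC(C)=O | intermediate
3 | (2E,6E)-3,7-dimethyl-8-oxoocta-2,6-dien-1-yl acetate | O=C/C(C)=C/CC/C(C)=C/COC(C)=O | intermediate
4 | 6-methylhept-5-en-2-one | CC(=O)CCC=C(C)C | starting material
5 | N'-(6-methylhept-5-en-2-ylidene)-2,4,6-triisopropylbenzenesulfonohydrazide | CC(CCC=C(C)C)=NNS(=O)(=O)c1c(C(C)C)cc(C(C)C)cc1C(C)C | intermediate
6 | (6-methylhepta-1,5-dien-2-yl)lithium (vinyllithium) | [Li]C(=C)CCC=C(C)C | intermediate
7 | 2-bromo-6-methylhepta-1,5-diene | C=C(Br)CCC=C(C)C | intermediate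
8 | (6-methylhepta-1,5-dien-2-yl)magnesium bromide (Grignard reagent) | C=C([Mg]Br)CCC=C(C)C | intermediate
9 | (2E,6R,7E)-3,7-dimethyl-6-(6-methylhepta-1,5-dien-2-yl)-8-(trimethylsilyloxy)octa-2,7-dien-1-yl acetate (TMS enol ether) | C[Si](C)(C)O/C=C(\C)[C@H](CC/C(C)=C/COC(C)=O)C(=C)CCC=C(C)C | intermediate
10 | (2E,6R,7E)-3,7-dimethyl-6-(6-methylhepta-1,5-dien-2-yl)-8-(trifluoromethylsulfonyloxy)octa-2,7-dien-1-yl acetate | O=S(=O)(O/C=C(\C)[C@H](CC/C(C)=C/COC(C)=O)C(=C)CCC=C(C)C)C(F)(F)F | intermediate
11 | (2E,6R,7E)-6-[(5E)-7-hydroxy-6-methylhepta-1,5-dien-2-yl]-3,7-dimethyl-8-(trifluoromethylsulfonyloxy)octa-2,7-dien-1-yl acetate | O=S(=O)(O/C=C(\C)[C@H](CC/C(C)=C/COC(C)=O)C(=C)CC/C=C(\C)CO)C(F)(F)F | intermediate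
12 | (2E,6R,7E)-3,7-dimethyl-6-[(5E)-6-methyl-7-oxohepta-1,5-dien-2-yl]-8-(trifluoromethylsulfonyloxy)octa-2,7-dien-1-yl acetate | O=S(=O)(O/C=C(\C)[C@H](CC/C(C)=C/COC(C)=O)C(=C)CC/C=C(\C)C=O)C(F)(F)F | intermediate
13 | (2E,6R,7E)-9-ethoxy-3,7-dimethyl-6-[(5E)-6-methyl-7-oxohepta-1,5-dien-2-yl]deca-2,7,9-trien-1-yl acetate | C=C(OCC)/C=C(\C)[C@H](CC/C(C)=C/COC(C)=O)C(=C)CC/C=C(\C)C=O | intermediate
14 | (13E)-15-acetoxy-2-ethoxy-ent-labda-1,8(17),13-trien-18-al (trans-fused cycloadduct enol ether; formyl equatorial on C4) | C=C1CC[C@@H]2[C@@](C)(C=O)CC(OCC)=C[C@@]2(C)[C@@H]1CC/C(C)=C/COC(C)=O | intermediate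
15 | (13E)-15-acetoxy-2-oxo-ent-labda-8(17),13-dien-18-al (trans-fused; formyl equatorial on C4) | C=C1CC[C@@H]2[C@@](C)(C=O)CC(=O)C[C@@]2(C)[C@@H]1CC/C(C)=C/COC(C)=O | intermediate
16 | bis-hydrazone of (13E)-15-hydroxy-2-oxo-ent-labda-8(17),13-dien-18-al | C=C1CC[C@@H]2[C@@](C)(C=NN)CC(=NN)C[C@@]2(C)[C@@H]1CC/C(C)=C/CO | intermediate
17 | ent-copalol, (2E)-3-methyl-5-[(1R,4aR,8aR)-5,5,8a-trimethyl-2-methylidenedecahydronaphthalen-1-yl]pent-2-en-1-ol | C=C1CC[C@@H]2C(C)(C)CCC[C@@]2(C)[C@@H]1CC/C(C)=C/CO | intermediate
18 | ent-copalyl hydrogen malonate, 3-{[(2E)-3-methyl-5-[(1R,4aR,8aR)-5,5,8a-trimethyl-2-methylidenedecahydronaphthalen-1-yl]pent-2-en-1-yl]oxy}-3-oxopropanoic acid | C=C1CC[C@@H]2C(C)(C)CCC[C@@]2(C)[C@@H]1CC/C(C)=C/COC(=O)CC(=O)O | target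

**Count**
Total steps: 11. Longest linear sequence: 9 steps (1, 2, 5, 6, 7, 8, 9, 10, 11) from geranyl acetate; steps 3 and 4 form the side branch.

**Steps most likely to fail**

1. Step 9 (key step). What may go wrong: the exo (tether-endo) mode or attack on the other diene face competes, giving cis-fused or C10-epimeric adducts, or the Lewis acid cleaves the enol ether before ring closure. Fallback: give up substrate control and run the same cycloaddition of 13 under reagent control with a chiral cationic oxazaborolidinium Lewis acid (CBS-type, activated by Tf2NH, CH2Cl2, −78 °C), the antipode being chosen to match C9. Such catalysts hold 2-substituted enals in a defined complex and impose the endo mode and the diene face. The same acidic work-up then gives 15. The fallback sets out from 13 and comes back at 15; it makes no new compound (F0).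

2. Step 5. What may go wrong: low enantioselectivity, or 1,2-addition, in the copper-catalysed addition to the α-branched enal. Fallback (auxiliary control in place of catalyst control), from 3:
   - Acetalisation with (2R,3R)-butane-2,3-diol (PPTS, benzene, water removal) should give (2E,6E)-7-[(4R,5R)-4,5-dimethyl-1,3-dioxolan-2-yl]-3-methylocta-2,6-dien-1-yl acetate F1. The diol antipode is chosen to give the 6R centre.
   - The alkenylcopper–BF3 reagent made from 7 (t-BuLi, CuI·PBu3, BF3·OEt2, Et2O, −78 °C) should open F1 by anti-SN2' attack at C9 to give (2E,6R,7E)-8-{[(2R,3R)-3-hydroxybutan-2-yl]oxy}-3,7-dimethyl-6-(6-methylhepta-1,5-dien-2-yl)octa-2,7-dien-1-yl acetate F2.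
   - Aqueous oxalic acid in THF should release (2E,6S)-3,7-dimethyl-6-(6-methylhepta-1,5-dien-2-yl)-8-oxooct-2-en-1-yl acetate F3 (C7 epimers; same spatial arrangement at C6 as in 10).
   - KHMDS then PhNTf2 (THF, −78 °C) should give 10, which would have to be separated from its (7Z) isomer because this enolisation does not fix the geometry. The fallback comes back at 10.

3. Step 6. What may go wrong: the ene step also attacks the 1,1-disubstituted alkene or the bis-allylic C9–H, or over-oxidation occurs. Fallback (oxidise the fragment before coupling), from 7: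
   - SeO2 (cat.)/t-BuOOH should give (2E)-6-bromo-2-methylhepta-2,6-dien-1-ol F4, in which only one alkene is reactive.
   - TBSCl/imidazole should give [(2E)-6-bromo-2-methylhepta-2,6-dien-1-yl]oxy(tert-butyl)dimethylsilane F5.
   - Under the conditions of step 5 with 3, F5 should give (2E,6R,7E)-6-[(5E)-7-(tert-butyldimethylsilyloxy)-6-methylhepta-1,5-dien-2-yl]-3,7-dimethyl-8-(trifluoromethylsulfonyloxy)octa-2,7-dien-1-yl acetate F6.
   - HF·pyridine in THF should then give 11. The fallback comes back at 11.

**Further compounds**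
F0 | step 9 | none | none
F1 | step 5 | (2E,6E)-7-[(4R,5R)-4,5-dimethyl-1,3-dioxolan-2-yl]-3-methylocta-2,6-dien-1-yl acetate | C[C@H]1OC(/C(C)=C/CC/C(C)=C/COC(C)=O)O[C@@H]1C
F2 | step 5 | (2E,6R,7E)-8-{[(2R,3R)-3-hydroxybutan-2-yl]oxy}-3,7-dimethyl-6-(6-methylhepta-1,5-dien-2-yl)octa-2,7-dien-1-yl acetate | C[C@@H](O)[C@@H](C)O/C=C(\C)[C@H](CC/C(C)=C/COC(C)=O)C(=C)CCC=C(C)C
F3 | step 5 | (2E,6S)-3,7-dimethyl-6-(6-methylhepta-1,5-dien-2-yl)-8-oxooct-2-en-1-yl acetate (C7 epimers) | O=CC(C)[C@H](CC/C(C)=C/COC(C)=O)C(=C)CCC=C(C)C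
F4 | step 6 | (2E)-6-bromo-2-methylhepta-2,6-dien-1-ol | OC/C(C)=C/CCC(Br)=C
F5 | step 6 | [(2E)-6-bromo-2-methylhepta-2,6-dien-1-yl]oxy(tert-butyl)dimethylsilane | CC(C)(C)[Si](C)(C)OC/C(C)=C/CCC(Br)=C
F6 | step 6 | (2E,6R,7E)-6-[(5E)-7-(tert-butyldimethylsilyloxy)-6-methylhepta-1,5-dien-2-yl]-3,7-dimethyl-8-(trifluoromethylsulfonyloxy)octa-2,7-dien-1-yl acetate | O=S(=O)(O/C=C(\C)[C@H](CC/C(C)=C/COC(C)=O)C(=C)CC/C=C(\C)CO[Si](C)(C)C(C)(C)C)C(F)(F)F
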